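## Structural features

The target is an unsymmetrical dimer of two 2-(2-phenylethyl)-4H-chromen-4-ones joined by one aryl–aryl bond between C5 of unit A and C5' of unit B. Unit A carries its free hydroxyl on C6, unit B on C8'. There is no sp3 stereocentre, so no stereocentres stand next to each other. The only stereogenic element is the C5–C5' axis, which has three ortho substituents (C4a with its peri carbonyl and C6–OH on unit A, C4a' with its peri carbonyl on unit B, opposite H on C6'). The fragile parts are the phenols (ring A is a hydroquinone-type arene, O on C6 para to O1 on C8a, and oxidises easily), the pyranones (opened by hydroxide, attacked at C2 by strong nucleophiles) and the vinylogously acidic CH2 groups on C2 and C2'. The real difficulty is the hindered, unsymmetrical biaryl bond between two electron-rich rings with different oxygen patterns, each with an acyl carbon ortho to the axis; a cross-coupling would have to join two ortho-acyl, ortho-oxygenated halves. The key step uses the fact that C4–C4a–C8a–O1 of unit A is a salicyloyl unit, while C5 (aryl), C6 (oxygen) and C7 form a three-carbon 1,3-dielectrophile. Ring A (C4a, C5, C6, C7, C8, C8a) can therefore be built from an acetoacetate unit (C4, C4a, C8a, C8) and an aryl 2-methoxy-3-oxopropanal unit, so the biaryl bond is inherited from the aryl–carbonyl bond of an aryl ketone and is never made by coupling. In unit B the adjacent oxygens on C8a' and C8' and the acyl carbon on C4a' correspond to a 2-bromo-3,4-dimethoxyphenyl group, with bromine marking C4a'.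

## Logic of the disconnections

16 ⇒ 14 (through 15). Cut: the O1'–C2' bond of the unit B pyranone and the three O–CH3 bonds. Reason: an ortho-oxygenated aryl alkynyl ketone is the open form of a chromone, and the methyl group that blocks the future ring oxygen can fall in the same operation that frees the two phenols. Gain: 14 has only robust methyl ethers and an open unit B. Demand: three demethylations must spare the alkynone, and closure must be 6-endo (pyranone), not 5-exo (benzofuranone).

14 ⇒ 12 + 13 + carbon monoxide. Cut: C4a'–C4' and C4'–C3'. Reason: a three-component carbonylative coupling places the carbonyl carbon and the whole side chain on the position marked by bromine, with no change of oxidation state afterwards. Gain: 12 and the purchased alkyne 13. Demand: oxidative addition at a bromide flanked by a methoxy group and the biaryl bond, and CO insertion faster than direct alkynylation.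

12 ⇒ 9 + 10 (through 11). Cut: C3–C4 and O1–C2 of the unit A pyranone. Reason: the ester carbon delivered by the key step already has the oxidation level of C4, so a salicylate plus a methyl ketone enolate gives the 1,3-diketone 11, which closes under acid. Gain: 9 and the purchased ketone 10. Demand: a Claisen condensation on a hindered ester next to a free phenol, enolisation of 10 on the methyl side, and an acid closure that leaves bromide and methyl ethers alone.

9 ⇒ 8 + 3. Cut: C7–C8 and C4a–C5, which removes ring A. Reason: this is the only cut that avoids making the hindered biaryl bond by coupling. Gain: an acyclic enone carrying one arene and a four-carbon diene. Demand: the diene terminus must bond to the silyloxy-bearing CH and the central carbon to the aryl ketone. The substitution pattern of 8 is kept after re-deriving the atom mapping: all three oxygens stay as methyl ethers, so that one reagent frees them at the end, and bromine stays as the handle because it has no ortho hydrogen (no aryne with amide bases) and tolerates Grignard reagent, NaH and TiCl4. The one refinement is that 8 is made and used crude as its E/Z mixture, since both isomers give the same titanium-bound electrophile and the silyl ether does not survive chromatography.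

3 ⇒ 2 ⇒ 1. Cut: the two O–Si bonds in turn. Reason: the diene is the doubly silylated dienolate of the acetoacetate. Gain: the purchased ester 1. Demand: exclusion of moisture; 3 is used without purification.

8 ⇒ 7 ⇒ 6. Cut: the O–Si bond of 8, then the C6–C7 bond (formyl carbon on the methoxy-bearing carbon). Reason: 6 has a single enolisable position, so formylation needs no regiocontrol. Gain: a simple α-methoxy ketone. Demand: silylation on the formyl oxygen; either silyl isomer would serve under TiCl4.

6 ⇒ 5 ⇒ 4. Cut: the C5–C6 bond between the former aldehyde carbon and the CH2OMe carbon, after a change of oxidation level. Reason: the aldehyde carbon of 4 becomes C5 and its ortho bromine is already in place. Gain: the purchased aldehyde 4. Demand: a methoxymethyl nucleophile that adds to the aldehyde without touching the aryl bromide.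

## Other disconnections considered

Alternative 1: The cut is at the two exocyclic bonds C2–CH2 and C2'–CH2, so both side chains would be attached last to a core without side chains, 6,8'-dimethoxy-4H,4'H-[5,5'-bichromene]-4,4'-dione A1.
- Forward key step: the redox-active ester 1,3-dioxoisoindolin-2-yl 3-phenylpropanoate A2 would be reduced at a carbon cathode with a sacrificial zinc anode. Loss of CO2 and phthalimide anion gives the 2-phenylethyl radical, which would add to the β-carbons C2 and C2'. Reduction and protonation would give the bis-chromanone A3 as diastereomers. No ring closes; dehydrogenation and demethylation would follow.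
- In its favour: both chains come from one cheap acid in one operation, C2 is the only β-position, and the reacting site is far from the crowded axis. Other side chains could be put on the same core.
- Against it here: the hindered C5–C5' bond is untouched by this cut, so A1 must still be assembled first. The addition must succeed twice on a substrate that is itself reducible. Primary radicals can be reduced further or dimerise. The pyranones are reduced only to be re-oxidised, through stereocentres the target does not have.
- Comparison, structure: the chosen plan solves the biaryl problem by building ring A, whereas this cut decorates a finished core.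
- Comparison, mechanism: the radical addition is the equal or the better of the Claisen condensation of step 8 in tolerance of crowding and in modularity, but it adds a redox detour.
- Comparison, step economy: three operations from A1 to 16 equal the three steps after the key step here, so the alternative would be ahead only if A1 could be reached in fewer than seven steps, which its biaryl makes unlikely.

Alternative 2: The cut removes both pyranones at once (C2–C3 and O1–C2 in each unit) and leads to the biaryl bis(2-hydroxyacetophenone) A4 and two molecules of ethyl 3-phenylpropanoate A5.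
- Forward key step: the polyanion of A4, formed with LiN(SiMe3)2, would be acylated twice by A5. HCl in acetic acid would then close both rings to the dimethyl ether A6, one demethylation from 16.
- In its favour: this is dependable chromone chemistry, two-directional, with no alkynone and no transition metal near the end. The hindered partner is the nucleophile and the unhindered ester the electrophile, the reverse of step 8 and the better arrangement.
- Against it here: the whole difficulty moves into A4, a tri-ortho-substituted unsymmetrical biaryl with an acetyl group on each side of the axis and differentiated oxygens. Its cross-coupling would join two ortho-acetyl, ortho-oxygenated halves, each needing its own regiocontrolled synthesis. A fourfold deprotonation and twofold acylation must go to completion.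
- Comparison, structure: the chosen plan uses two different pyranone syntheses, which is less symmetrical, but it never couples two hindered arenes.
- Comparison, mechanism: the end game of this alternative is the better one; its biaryl formation is weaker than an aromatising cyclocondensation.
- Comparison, step economy: two steps from A4 to 16 against three from 9 to 16, so the end game is shorter by one step, but A4 is expected to cost more steps than the seven that lead to 9.

Alternative 3: Two bonds to ring A are cut together, the biaryl bond C5–C5' and C4a–C4, which divides the molecule into a unit B aryllithium, a symmetrical aryne and a one-carbon electrophile.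
- Forward key step: lithium 2,2,6,6-tetramethylpiperidide would deprotonate 2-bromo-1,4-dimethoxybenzene A7 between bromine and methoxy, and loss of LiBr would release 3,6-dimethoxybenzyne A8. The aryllithium from 2-(6-bromo-2,3-dimethoxyphenyl)-1,3-dioxolane A9 would add to it, and DMF would formylate the new ortho-lithiated biaryl to give 2-[2-(1,3-dioxolan-2-yl)-3,4-dimethoxyphenyl]-3,6-dimethoxybenzaldehyde A10. No ring closes.
- In its favour: it is the most convergent plan, giving the biaryl bond and the C4 carbon in one flask from two simple arenes. The aryne is symmetrical, so regiochemistry is not in question.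
- Against it here: three organolithium species coexist. The aryllithium can exchange halogen or proton with A7, the biaryllithium can add to a second aryne, and the nucleophile is hindered by its ortho acetal. After the key step neither pyranone exists: each aldehyde carbon must be extended by an alkynyl unit, oxidised and closed with demethylation, about six further operations.
- Comparison, structure: A10 holds C4 and C4' at the aldehyde level, so oxidation-state changes are needed that the ester carbon of 9 and the CO insertion of step 9 avoid.
- Comparison, mechanism: on regiocontrol the alternative is the equal of the chosen plan and on convergence it is better. Its chemoselectivity rests on relative rates, whereas the cyclocondensation is driven by aromatisation.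
- Comparison, step economy: roughly two steps to A9, the key step and about six more are about equal to the ten steps here.

Key step: step 7

Assumption 1: the C5–C5' axis is treated as configurationally undefined (racemic if rotation is slow), since the target carries no axial descriptor; 9, 11, 12, 14, 15 and 16 are drawn without it.
Assumption 2: 2-bromo-3,4-dimethoxybenzaldehyde (4) is taken as a catalogue compound.

Step 1
Reactants: 1 methyl acetoacetate
Product: 2 methyl 3-(trimethylsilyloxy)but-2-enoate (E/Z mixture)
Conditions: Me3SiCl, Et3N, toluene, 20 °C; filtration, distillation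
Reagents that add atoms: chlorotrimethylsilane, C[Si](C)(C)Cl
Why: O-silylation of the enol of a β-keto ester under soft enolisation; precipitation of the ammonium chloride drives the reaction.

Step 2
Reactants: 2 methyl 3-(trimethylsilyloxy)but-2-enoate
Product: 3 1-methoxy-1,3-bis(trimethylsilyloxy)buta-1,3-diene (mixture of geometric isomers)
Conditions: LiN(iPr)2 (commercial solution), THF, −78 °C; Me3SiCl, −78 → 20 °C; hexane, filtration; used crude
Reagents that add atoms: chlorotrimethylsilane, C[Si](C)(C)Cl
Why: The amide base removes a γ-proton to give the extended dienolate, which is silylated on the ester oxygen (standard preparation of a 1,3-bis(silyloxy)diene).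

Step 3
Reactants: 4 2-bromo-3,4-dimethoxybenzaldehyde
Product: 5 1-(2-bromo-3,4-dimethoxyphenyl)-2-methoxyethan-1-ol (racemic)
Conditions: MeOCH2MgCl (from MeOCH2Cl and Mg, THF, −20 °C), THF, −78 → 0 °C; aq. NH4Cl
Reagents that add atoms: methoxymethylmagnesium chloride, COC[Mg]Cl
Why: Grignard 1,2-addition to the aldehyde; an alkyl Grignard reagent does not exchange with an electron-rich aryl bromide at this temperature. The carbinol centre forms racemic and is removed in step 4.

Step 4
Reactants: 5 1-(2-bromo-3,4-dimethoxyphenyl)-2-methoxyethan-1-ol
Product: 6 1-(2-bromo-3,4-dimethoxyphenyl)-2-methoxyethan-1-one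
Conditions: Dess–Martin periodinane, NaHCO3, CH2Cl2, 0 → 20 °C
Reagents that add atoms: none
Why: Dess–Martin oxidation of a secondary benzylic alcohol under buffered, neutral conditions; aryl bromide, methyl ethers and the α-methoxy group are untouched.

Step 5
Reactants: 6 1-(2-bromo-3,4-dimethoxyphenyl)-2-methoxyethan-1-one
Product: 7 1-(2-bromo-3,4-dimethoxyphenyl)-3-hydroxy-2-methoxyprop-2-en-1-one (enol form of the 2-methoxy-3-oxopropanal; geometry not fixed)
Conditions: NaH, HCO2Et, THF (cat. EtOH), 0 → 20 °C; then cold dil. HCl
Reagents that add atoms: ethyl formate, CCOC=O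
Why: Crossed Claisen formylation at the only enolisable carbon (CH2 between carbonyl and methoxy); formation of the stable sodium enolate of the product drives the equilibrium.

Step 6
Reactants: 7 1-(2-bromo-3,4-dimethoxyphenyl)-3-hydroxy-2-methoxyprop-2-en-1-one
Product: 8 1-(2-bromo-3,4-dimethoxyphenyl)-2-methoxy-3-(trimethylsilyloxy)prop-2-en-1-one (E/Z mixture)
Conditions: Me3SiCl, Et3N, toluene, 20 °C; filtration under argon; used crude
Reagents that add atoms: chlorotrimethylsilane, C[Si](C)(C)Cl
Why: O-silylation of the enolised formyl group of a hydroxymethylene ketone with silyl chloride and amine, the standard route to 3-silyloxy-2-en-1-ones.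

Step 7
Reactants: 8 1-(2-bromo-3,4-dimethoxyphenyl)-2-methoxy-3-(trimethylsilyloxy)prop-2-en-1-one; 3 1-methoxy-1,3-bis(trimethylsilyloxy)buta-1,3-diene
Product: 9 methyl 2-(2-bromo-3,4-dimethoxyphenyl)-6-hydroxy-3-methoxybenzoate
Conditions: TiCl4, CH2Cl2, 4 Å molecular sieves, −78 → 20 °C; then 10% aq. HCl
Reagents that add atoms: none
Why: TiCl4 binds the carbonyl oxygen of 8 (probably chelated by the 2-methoxy group), and the terminal carbon of 3, its most nucleophilic and least hindered position, adds in a Mukaiyama–Michael sense to the silyloxy-bearing CH; loss of silanolate restores an enone and completes the C7–C8 bond. The central carbon of the resulting titanium 1,3-dicarbonyl enolate then attacks the aryl ketone in an intramolecular aldol addition (C4a–C5), a 6-(enolendo)-exo-trig closure, and loss of water with enolisation aromatises ring A, which makes the sequence irreversible. The closest known reaction type is the TiCl4-mediated formal (3+3) cyclocondensation of 1,3-bis(silyloxy)buta-1,3-dienes with 3-silyloxy-2-en-1-ones, including 2-substituted enones made by formylation of ketones. No stereocentre forms; the biaryl axis is left uncontrolled. The selectivity needed is regiochemical: the diene terminus must bond to the CH and not to the ketone carbon. This is secured because the CH is an unhindered vinylogous acyl position, whereas the ketone carbon is shielded by the ortho bromine and deactivated by conjugation with an electron-rich ring, so it reacts only intramolecularly. Both geometric isomers of 8 and of 3 converge, since the push–pull double bond isomerises under the Lewis acid and all double-bond geometry is lost on aromatisation.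

Step 8
Reactants: 9 methyl 2-(2-bromo-3,4-dimethoxyphenyl)-6-hydroxy-3-methoxybenzoate; 10 4-phenylbutan-2-one
Product: 12 5-(2-bromo-3,4-dimethoxyphenyl)-6-methoxy-2-(2-phenylethyl)-4H-chromen-4-one, via aryl 1,3-diketone 11 (not isolated)
Conditions: LiN(iPr)2 (3.3 equiv), 10 (3.5 equiv), THF, −78 °C; then 9, −78 → 20 °C; AcOH quench, evaporation; conc. HCl, AcOH, 70 °C
Reagents that add atoms: none
Why: Crossed Claisen condensation of the kinetic methyl-side lithium enolate of 10 (in excess, since the phenol and the product diketone each consume one equivalent) with the lithium-chelated salicylate ester, then acid-catalysed cyclodehydration of the o-hydroxyaryl 1,3-diketone to the pyranone. The bromide has no ortho hydrogen, so no aryne can form, and bromide and methyl ethers are stable to HCl/AcOH.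

Step 9
Reactants: 12 5-(2-bromo-3,4-dimethoxyphenyl)-6-methoxy-2-(2-phenylethyl)-4H-chromen-4-one; 13 4-phenylbut-1-yne
Product: 14 5-[3,4-dimethoxy-2-(5-phenylpent-2-ynoyl)phenyl]-6-methoxy-2-(2-phenylethyl)-4H-chromen-4-one
Conditions: [Pd(cinnamyl)Cl]2 (cat.), BuPAd2 (cat.), CO (10 bar), K2CO3, DMF, 100 °C
Reagents that add atoms: carbon monoxide, [C-]#[O+]
Why: Carbonylative Sonogashira coupling of an aryl bromide: zerovalent palladium with the bulky, electron-rich phosphine inserts into the hindered C–Br bond, CO insertion is favoured by relief of strain at the di-ortho-substituted aryl–palladium bond, and the alkynyl group is transferred and eliminated as the ynone. No copper is used, which disfavours direct alkynylation and alkyne homocoupling.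

Step 10
Reactants: 14 5-[3,4-dimethoxy-2-(5-phenylpent-2-ynoyl)phenyl]-6-methoxy-2-(2-phenylethyl)-4H-chromen-4-one
Product: 16 6,8'-dihydroxy-2,2'-bis(2-phenylethyl)-4H,4'H-[5,5'-bichromene]-4,4'-dione (CNP0392394.0), via trihydroxy ynone 15 (not isolated)
Conditions: BBr3 (excess), CH2Cl2, −78 → 20 °C; MeOH, 0 °C, evaporation; Et2NH, EtOH, 20 °C, under argon; dil. HCl
Reagents that add atoms: none
Why: BBr3 cleaves the three aryl methyl ethers, the one ortho to the alkynone first through chelation, and the freed ortho phenol adds to the alkynone in a 6-endo-dig oxa-Michael closure. The amine treatment completes closure through a β-aminoenone (or the β-bromoenone from HBr addition) by addition–elimination, a path that leads only to the six-membered pyranone. BBr3 demethylation of methoxy-2-(2-phenylethyl)chromones is standard and leaves pyranone and side chains intact.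

## Compound list

1 | methyl acetoacetate | COC(=O)CC(C)=O | starting material
2 | methyl 3-(trimethylsilyloxy)but-2-enoate (E/Z mixture) | COC(=O)C=C(C)O[Si](C)(C)C | intermediate
3 | 1-methoxy-1,3-bis(trimethylsilyloxy)buta-1,3-diene (mixture of geometric isomers) | C=C(O[Si](C)(C)C)C=C(OC)O[Si](C)(C)C | intermediate
4 | 2-bromo-3,4-dimethoxybenzaldehyde | COc1ccc(C=O)c(Br)c1OC | starting material
5 | 1-(2-bromo-3,4-dimethoxyphenyl)-2-methoxyethan-1-ol (racemic) | COCC(O)c1ccc(OC)c(OC)c1Br | intermediate
6 | 1-(2-bromo-3,4-dimethoxyphenyl)-2-methoxyethan-1-one | COCC(=O)c1ccc(OC)c(OC)c1Br | intermediate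
7 | 1-(2-bromo-3,4-dimethoxyphenyl)-3-hydroxy-2-methoxyprop-2-en-1-one (enol tautomer, geometry not fixed) | COc1ccc(C(=O)C(OC)=CO)c(Br)c1OC | intermediate
8 | 1-(2-bromo-3,4-dimethoxyphenyl)-2-methoxy-3-(trimethylsilyloxy)prop-2-en-1-one (E/Z mixture) | COc1ccc(C(=O)C(OC)=CO[Si](C)(C)C)c(Br)c1OC | intermediate
9 | methyl 2-(2-bromo-3,4-dimethoxyphenyl)-6-hydroxy-3-methoxybenzoate | COC(=O)c1c(O)ccc(OC)c1-c1ccc(OC)c(OC)c1Br | intermediate
10 | 4-phenylbutan-2-one | CC(=O)CCc1ccccc1 | starting material
11 | 1-[2-(2-bromo-3,4-dimethoxyphenyl)-6-hydroxy-3-methoxyphenyl]-5-phenylpentane-1,3-dione (not isolated) | O=C(CC(=O)CCc1ccccc1)c1c(O)ccc(OC)c1-c1ccc(OC)c(OC)c1Br | intermediate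
12 | 5-(2-bromo-3,4-dimethoxyphenyl)-6-methoxy-2-(2-phenylethyl)-4H-chromen-4-one | O=c1cc(CCc2ccccc2)oc2ccc(OC)c(-c3ccc(OC)c(OC)c3Br)c12 | intermediate
13 | 4-phenylbut-1-yne | C#CCCc1ccccc1 | starting material
14 | 5-[3,4-dimethoxy-2-(5-phenylpent-2-ynoyl)phenyl]-6-methoxy-2-(2-phenylethyl)-4H-chromen-4-one | O=c1cc(CCc2ccccc2)oc2ccc(OC)c(-c3ccc(OC)c(OC)c3C(=O)C#CCCc3ccccc3)c12 | intermediate
15 | 5-[3,4-dihydroxy-2-(5-phenylpent-2-ynoyl)phenyl]-6-hydroxy-2-(2-phenylethyl)-4H-chromen-4-one (not isolated) | O=c1cc(CCc2ccccc2)oc2ccc(O)c(-c3ccc(O)c(O)c3C(=O)C#CCCc3ccccc3)c12 | intermediate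
16 | 6,8'-dihydroxy-2,2'-bis(2-phenylethyl)-4H,4'H-[5,5'-bichromene]-4,4'-dione (CNP0392394.0) | O=c1cc(CCc2ccccc2)oc2ccc(O)c(-c3ccc(O)c4oc(CCc5ccccc5)cc(=O)c34)c12 | target

## Step count and least certain steps

Total: 10 steps. Longest linear sequence: 8 steps (steps 3 to 10, from 4 to 16); steps 1 and 2 form the diene branch that joins at step 7.

Step 7 (key step). Most likely to go wrong: the aldol closure onto the ortho-bromoaryl ketone may be slow, so the open-chain Michael adduct is hydrolysed on work-up. Alternatively 8 may be desilylated back to 7 by adventitious HCl before it couples. Attack of the diene terminus on the ketone would give the regioisomeric salicylate. Fallback, setting out from 7: HC(OMe)3, MeOH and catalytic TsOH convert the formyl carbon into its dimethyl acetal, 1-(2-bromo-3,4-dimethoxyphenyl)-2,3,3-trimethoxypropan-1-one F1. F1 and 3 with TiCl4 in CH2Cl2 (the β-keto acetal variant of the salicylate synthesis, in which the oxocarbenium ion from the acetal is necessarily the first electrophile) should give 9, where the route is rejoined.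

Step 8. Most likely to go wrong: incomplete acylation, because the phenoxide lowers the electrophilicity of an ester that is already flanked on both sides. Competing self-aldol of 10 and acylation through the internal enolate are further risks. Fallback, setting out from 9:
- LiAlH4 in THF at 0 °C reduces the ester to 3-(2-bromo-3,4-dimethoxyphenyl)-2-(hydroxymethyl)-4-methoxyphenol F2.
- MnO2 oxidises the benzylic alcohol to 2-(2-bromo-3,4-dimethoxyphenyl)-6-hydroxy-3-methoxybenzaldehyde F3.
- The lithium acetylide of 13 (n-BuLi, THF, −78 °C, in excess for the phenol) adds to give 1-[2-(2-bromo-3,4-dimethoxyphenyl)-6-hydroxy-3-methoxyphenyl]-5-phenylpent-2-yn-1-ol F4.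
- MnO2 gives 1-[2-(2-bromo-3,4-dimethoxyphenyl)-6-hydroxy-3-methoxyphenyl]-5-phenylpent-2-yn-1-one F5.
- Et2NH in EtOH closes F5 6-endo to 12.

Step 9. Most likely to go wrong: slow oxidative addition at the di-ortho-substituted, electron-rich bromide under CO; direct alkynylation without CO uptake; base-induced isomerisation of the alkyl ynone at 100 °C. Fallback, setting out from 12: reductive carbonylation (Pd(OAc)2, BuPAd2, CO/H2, TMEDA, toluene, 100 °C), a formylation that is well established for hindered aryl bromides and involves no alkyne, gives 2,3-dimethoxy-6-[6-methoxy-4-oxo-2-(2-phenylethyl)-4H-chromen-5-yl]benzaldehyde F6. The lithium acetylide of 13 at −78 °C adds to the aldehyde, which is far more electrophilic than the vinylogous ester carbonyl of the pyranone, to give 5-[2-(1-hydroxy-5-phenylpent-2-yn-1-yl)-3,4-dimethoxyphenyl]-6-methoxy-2-(2-phenylethyl)-4H-chromen-4-one F7. Dess–Martin oxidation of F7 gives 14.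

Step 10. Most likely to go wrong: addition of HBr or of boron species across the alkynone with decomposition before ring closure, 5-exo closure to a benzofuranone, incomplete cleavage of the hindered 6-methoxy group, and air oxidation of the catechol stage under base. Fallback, setting out from 14:
- BCl3 (CH2Cl2, −78 → 0 °C) removes only the methyl group ortho to the alkynone by chelation control and gives 5-[3-hydroxy-4-methoxy-2-(5-phenylpent-2-ynoyl)phenyl]-6-methoxy-2-(2-phenylethyl)-4H-chromen-4-one F8.
- Et2NH in EtOH closes the pyranone to 6,8'-dimethoxy-2,2'-bis(2-phenylethyl)-4H,4'H-[5,5'-bichromene]-4,4'-dione F9 (the same compound as A6).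
- BBr3 in CH2Cl2 on this robust bis-chromone, which no longer holds an alkynone, removes the two remaining methyl groups and gives 16.

Step 3. Most likely to go wrong: decomposition of the thermally unstable Grignard reagent before addition, leaving unreacted aldehyde. Fallback, setting out from 4: Corey–Chaykovsky epoxidation (Me3SI, NaH, DMSO/THF) gives 2-(2-bromo-3,4-dimethoxyphenyl)oxirane F10. NaOMe in MeOH opens F10 at the unhindered terminal carbon and gives 5.

## Further compounds

F1 | step 7 | 1-(2-bromo-3,4-dimethoxyphenyl)-2,3,3-trimethoxypropan-1-one (racemic) | COC(OC)C(OC)C(=O)c1ccc(OC)c(OC)c1Br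
F2 | step 8 | 3-(2-bromo-3,4-dimethoxyphenyl)-2-(hydroxymethyl)-4-methoxyphenol | OCc1c(O)ccc(OC)c1-c1ccc(OC)c(OC)c1Br
F3 | step 8 | 2-(2-bromo-3,4-dimethoxyphenyl)-6-hydroxy-3-methoxybenzaldehyde | O=Cc1c(O)ccc(OC)c1-c1ccc(OC)c(OC)c1Br
F4 | step 8 | 1-[2-(2-bromo-3,4-dimethoxyphenyl)-6-hydroxy-3-methoxyphenyl]-5-phenylpent-2-yn-1-ol (racemic) | OC(C#CCCc1ccccc1)c1c(O)ccc(OC)c1-c1ccc(OC)c(OC)c1Br
F5 | step 8 | 1-[2-(2-bromo-3,4-dimethoxyphenyl)-6-hydroxy-3-methoxyphenyl]-5-phenylpent-2-yn-1-one | O=C(C#CCCc1ccccc1)c1c(O)ccc(OC)c1-c1ccc(OC)c(OC)c1Br
F6 | step 9 | 2,3-dimethoxy-6-[6-methoxy-4-oxo-2-(2-phenylethyl)-4H-chromen-5-yl]benzaldehyde | O=Cc1c(OC)c(OC)ccc1-c1c(OC)ccc2oc(CCc3ccccc3)cc(=O)c12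
F7 | step 9 | 5-[2-(1-hydroxy-5-phenylpent-2-yn-1-yl)-3,4-dimethoxyphenyl]-6-methoxy-2-(2-phenylethyl)-4H-chromen-4-one (racemic, carbinol centre uncontrolled) | OC(C#CCCc1ccccc1)c1c(OC)c(OC)ccc1-c1c(OC)ccc2oc(CCc3ccccc3)cc(=O)c12
F8 | step 10 | 5-[3-hydroxy-4-methoxy-2-(5-phenylpent-2-ynoyl)phenyl]-6-methoxy-2-(2-phenylethyl)-4H-chromen-4-one | O=c1cc(CCc2ccccc2)oc2ccc(OC)c(-c3ccc(OC)c(O)c3C(=O)C#CCCc3ccccc3)c12
F9 | step 10 | 6,8'-dimethoxy-2,2'-bis(2-phenylethyl)-4H,4'H-[5,5'-bichromene]-4,4'-dione | O=c1cc(CCc2ccccc2)oc2ccc(OC)c(-c3ccc(OC)c4oc(CCc5ccccc5)cc(=O)c34)c12
F10 | step 3 | 2-(2-bromo-3,4-dimethoxyphenyl)oxirane (racemic) | COc1ccc(C2CO2)c(Br)c1OC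
A1 | alternative 1 | 6,8'-dimethoxy-4H,4'H-[5,5'-bichromene]-4,4'-dione | O=c1ccoc2ccc(OC)c(-c3ccc(OC)c4occc(=O)c34)c12
A2 | alternative 1 | 1,3-dioxoisoindolin-2-yl 3-phenylpropanoate | O=C(CCc1ccccc1)ON1C(=O)c2ccccc2C1=O
A3 | alternative 1 | 6,8'-dimethoxy-2,2'-bis(2-phenylethyl)-5,5'-bichroman-4,4'-dione (mixture of diastereomers) | O=C1CC(CCc2ccccc2)Oc2ccc(OC)c(-c3ccc(OC)c4OC(CCc5ccccc5)CC(=O)c34)c12
A4 | alternative 2 | 1-[2-(2-acetyl-3-hydroxy-4-methoxyphenyl)-6-hydroxy-3-methoxyphenyl]ethan-1-one | CC(=O)c1c(O)ccc(OC)c1-c1ccc(OC)c(O)c1C(C)=O
A5 | alternative 2 | ethyl 3-phenylpropanoate | CCOC(=O)CCc1ccccc1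
A6 | alternative 2 | 6,8'-dimethoxy-2,2'-bis(2-phenylethyl)-4H,4'H-[5,5'-bichromene]-4,4'-dione | O=c1cc(CCc2ccccc2)oc2ccc(OC)c(-c3ccc(OC)c4oc(CCc5ccccc5)cc(=O)c34)c12
A7 | alternative 3 | 2-bromo-1,4-dimethoxybenzene | COc1ccc(OC)c(Br)c1
A8 | alternative 3 | 3,6-dimethoxybenzyne (1,4-dimethoxy-2,3-didehydrobenzene) | COC1=CC=C(OC)C#C1
A9 | alternative 3 | 2-(6-bromo-2,3-dimethoxyphenyl)-1,3-dioxolane | COc1ccc(Br)c(C2OCCO2)c1OC
A10 | alternative 3 | 2-[2-(1,3-dioxolan-2-yl)-3,4-dimethoxyphenyl]-3,6-dimethoxybenzaldehyde | COc1ccc(OC)c(C=O)c1-c1ccc(OC)c(OC)c1C1OCCO1
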